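**Retrosynthetic overview**
- Planaic acid is cut at the depside ester C(=O)–O bond into the ring A acid (2,4-dimethoxy-6-pentylbenzoic acid) and the ring B phenol, carried as its benzyl ester; hydrogenolysis of that ester is the last step.
- The strategy rests on ring A: the carboxyl carbon on C1 sits between the C2 methoxy oxygen and the C6 pentyl chain, with a second methoxy on C4. This is the substitution left when a 3-methoxyaryne takes a carbon nucleophile at the far aryne carbon and a carbon electrophile at the near one.
- Ring A acid therefore comes from 3,5-dimethoxybenzyne + pentylmagnesium bromide + CO2, with the aryne released from 1,2-dibromo-3,5-dimethoxybenzene (NBS bromination of 1-bromo-3,5-dimethoxybenzene).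
- Ring B comes from olivetol: carboxylation, benzyl ester, then 4-O-MOM protection, 2-O-methylation and MOM removal.
- No ring is formed in the route; both benzene rings are purchased.

Key step: step 3

Assumption: Grignard species are drawn as monomeric RMgBr, and the first metalation of the dibromide is drawn at the bromine next to the methoxy group; metalation at the other bromine would lead to the same aryne.

**Route**

Step 1
Reactants: 1 1-bromo-3,5-dimethoxybenzene
Product: 2 1,2-dibromo-3,5-dimethoxybenzene
Conditions: NBS, MeCN, 0 °C to rt
Reagents that add atoms: N-bromosuccinimide, O=C1CCC(=O)N1Br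
Why: Electrophilic aromatic bromination should go at C2, para to one methoxy and ortho to the other, because the position between the two methoxy groups is more hindered, which places the new bromine next to the existing one.

Step 2
Reactants: 3 1-bromopentane
Product: 4 pentylmagnesium bromide (used as THF solution)
Conditions: Mg turnings, I2 (cat.), THF, gentle reflux
Reagents that add atoms: magnesium, [Mg]
Why: Grignard reagent formation by insertion of magnesium into a primary alkyl bromide is routine.

Step 3
Reactants: 2 1,2-dibromo-3,5-dimethoxybenzene; 4 pentylmagnesium bromide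
Product: 8 2,4-dimethoxy-6-pentylbenzoic acid, via ortho-bromoaryl Grignard 5 (not isolated), via 3,5-dimethoxybenzyne 6 (not isolated), via pentylated aryl Grignard 7 (not isolated)
Conditions: Mg turnings, excess 4, THF, reflux, slow addition of 2; then CO2 (gas), −20 °C to rt; then aq HCl
Reagents that add atoms: carbon dioxide, O=C=O
Why: Magnesium inserts into one C–Br bond of 2 (bromine–magnesium exchange with 4 would lead to the same species) and the ortho-bromoarylmagnesium 5 loses MgBr2 by 1,2-elimination in refluxing THF to give aryne 6; excess 4 then adds across the strained triple bond (carbomagnesiation) to give arylmagnesium 7, whose C–Mg bond is carboxylated by CO2 (Grignard carboxylation) and protonated on work-up. The closest known reaction type is the one-pot Grignard–aryne coupling of ortho-dihaloarenes with electrophilic quench of the resulting arylmagnesium, together with organometal additions to 3-methoxybenzynes used to make 6-alkyl-2-methoxybenzoic acids. No ring is closed and no stereocentre is created; the step forms the aryl–pentyl and aryl–carboxyl bonds. The step needs regioselective addition to the unsymmetrical aryne: the methoxy group on the carbon next to the triple bond withdraws σ-electron density and distorts the aryne so that the nucleophile attacks the far aryne carbon, leaving the carbanionic carbon ortho to oxygen where induction and O→Mg coordination stabilise it, while the second methoxy group, para to that carbon, should have only a small influence. Which bromine is metalated first is immaterial because both paths converge on 6, and slow addition of 2 to excess 4 keeps the aryne concentration low so that 7 does not compete with 4 as the nucleophile.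

Step 4
Reactants: 9 olivetol (5-pentylbenzene-1,3-diol)
Product: 10 olivetolic acid (2,4-dihydroxy-6-pentylbenzoic acid)
Conditions: MeOMgOCO2Me (2 M in DMF), 120 °C; then cold aq HCl
Reagents that add atoms: methyl magnesium carbonate, COC(=O)O[Mg]OC
Why: Kolbe–Schmitt-type ortho-carboxylation with magnesium methyl carbonate should carboxylate the ring carbon flanked by a hydroxyl and the pentyl chain, the product being held as a magnesium salicylate chelate that pulls the equilibrium forward.

Step 5
Reactants: 10 olivetolic acid
Product: 11 benzyl 2,4-dihydroxy-6-pentylbenzoate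
Conditions: BnBr, KHCO3, DMF, rt
Reagents that add atoms: benzyl bromide, BrCc1ccccc1
Why: Carboxylate O-alkylation (SN2) is selective because the weak base KHCO3 ionises only the carboxylic acid, so both phenols stay free.

Step 6
Reactants: 11 benzyl 2,4-dihydroxy-6-pentylbenzoate
Product: 12 benzyl 2-hydroxy-4-(methoxymethoxy)-6-pentylbenzoate
Conditions: MOMCl, iPr2NEt, CH2Cl2, 0 °C
Reagents that add atoms: chloromethyl methyl ether, COCCl
Why: Selective MOM etherification should occur at the 4-hydroxyl because the 2-hydroxyl is tied up in a hydrogen bond to the ester carbonyl and is much less nucleophilic.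

Step 7
Reactants: 12 benzyl 2-hydroxy-4-(methoxymethoxy)-6-pentylbenzoate
Product: 13 benzyl 2-methoxy-4-(methoxymethoxy)-6-pentylbenzoate
Conditions: MeI, K2CO3, DMF, rt to 50 °C
Reagents that add atoms: iodomethane, CI
Why: Williamson ether synthesis on the remaining chelated phenol proceeds under carbonate base in DMF, conditions to which the MOM acetal and the hindered benzyl ester are inert.

Step 8
Reactants: 13 benzyl 2-methoxy-4-(methoxymethoxy)-6-pentylbenzoate
Product: 14 benzyl 4-hydroxy-2-methoxy-6-pentylbenzoate
Conditions: aq HCl (3 M), THF, 40 °C
Reagents that add atoms: none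
Why: Acid-catalysed acetal hydrolysis removes the aryl MOM ether, while the 2,6-disubstituted benzyl benzoate and the aryl methyl ether are not cleaved by dilute acid.

Step 9
Reactants: 8 2,4-dimethoxy-6-pentylbenzoic acid; 14 benzyl 4-hydroxy-2-methoxy-6-pentylbenzoate
Product: 16 benzyl planaate (benzyl 4-[(2,4-dimethoxy-6-pentylbenzoyl)oxy]-2-methoxy-6-pentylbenzoate), via mixed trifluoroacetic anhydride 15 (not isolated)
Conditions: (CF3CO)2O, toluene, rt; aq NaHCO3 work-up
Reagents that add atoms: none
Why: Trifluoroacetic anhydride-mediated esterification (mixed anhydride with acylium character, stabilised by the ortho and para methoxy groups) is the standard depside coupling, and 14 offers a single free hydroxyl while its acid is masked as the benzyl ester.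

Step 10
Reactants: 16 benzyl planaate
Product: 17 planaic acid
Conditions: H2 (1 atm), Pd/C (10 wt%), EtOAc, rt
Reagents that add atoms: none
Why: Catalytic hydrogenolysis cleaves only the benzylic C–O bond of the benzyl ester, leaving the diaryl ester, the methyl ethers and both arenes untouched.

**Compound list**
1 | 1-bromo-3,5-dimethoxybenzene | COc1cc(Br)cc(OC)c1 | starting material
2 | 1,2-dibromo-3,5-dimethoxybenzene | COc1cc(OC)c(Br)c(Br)c1 | intermediate
3 | 1-bromopentane | CCCCCBr | starting material
4 | pentylmagnesium bromide | CCCCC[Mg]Br | intermediate
5 | 2-bromo-4,6-dimethoxyphenylmagnesium bromide | COc1cc(OC)c([Mg]Br)c(Br)c1 | intermediate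
6 | 3,5-dimethoxybenzyne (3,5-dimethoxy-1,2-didehydrobenzene) | COC1=CC(OC)=CC#C1 | intermediate
7 | 2,4-dimethoxy-6-pentylphenylmagnesium bromide | CCCCCc1cc(OC)cc(OC)c1[Mg]Br | intermediate
8 | 2,4-dimethoxy-6-pentylbenzoic acid | CCCCCc1cc(OC)cc(OC)c1C(=O)O | intermediate
9 | olivetol (5-pentylbenzene-1,3-diol) | CCCCCc1cc(O)cc(O)c1 | starting material
10 | olivetolic acid (2,4-dihydroxy-6-pentylbenzoic acid) | CCCCCc1cc(O)cc(O)c1C(=O)O | intermediate
11 | benzyl 2,4-dihydroxy-6-pentylbenzoate | CCCCCc1cc(O)cc(O)c1C(=O)OCc1ccccc1 | intermediate
12 | benzyl 2-hydroxy-4-(methoxymethoxy)-6-pentylbenzoate | CCCCCc1cc(OCOC)cc(O)c1C(=O)OCc1ccccc1 | intermediate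
13 | benzyl 2-methoxy-4-(methoxymethoxy)-6-pentylbenzoate | CCCCCc1cc(OCOC)cc(OC)c1C(=O)OCc1ccccc1 | intermediate
14 | benzyl 4-hydroxy-2-methoxy-6-pentylbenzoate | CCCCCc1cc(O)cc(OC)c1C(=O)OCc1ccccc1 | intermediate
15 | 2,4-dimethoxy-6-pentylbenzoic trifluoroacetic anhydride | CCCCCc1cc(OC)cc(OC)c1C(=O)OC(=O)C(F)(F)F | intermediate
16 | benzyl planaate (benzyl 4-[(2,4-dimethoxy-6-pentylbenzoyl)oxy]-2-methoxy-6-pentylbenzoate) | CCCCCc1cc(OC(=O)c2c(CCCCC)cc(OC)cc2OC)cc(OC)c1C(=O)OCc1ccccc1 | intermediate
17 | planaic acid | CCCCCc1cc(OC(=O)c2c(CCCCC)cc(OC)cc2OC)cc(OC)c1C(=O)O | target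

**Step count**
Total: 10 steps. Longest linear sequence: 7 steps (steps 4 to 10, from olivetol).

**Steps most likely to fail**

1. Step 3. The aryne may be reduced by β-hydride transfer from the pentyl Grignard instead of being alkylated, or be captured by the newly formed arylmagnesium. Elimination of MgBr2 may also stall, so that only debrominated material is recovered after the quench. Carboxylation of surplus alkyl Grignard adds a fatty acid that burdens the isolation. Fallback, setting out from olivetol 9 and returning at 8: exhaustive O-methylation (Me2SO4, K2CO3, acetone, reflux) should give 1,3-dimethoxy-5-pentylbenzene F1; Vilsmeier–Haack formylation (POCl3, DMF, then aqueous hydrolysis), directed para to one methoxy and ortho to the chain, should give 2,4-dimethoxy-6-pentylbenzaldehyde F2; Pinnick oxidation (NaClO2, NaH2PO4, 2-methyl-2-butene, t-BuOH/H2O) then delivers acid 8.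

2. Step 4. Carboxylation may stop short of completion, the electron-rich salicylic acid may decarboxylate during acidic work-up and drying, and some carboxylation between the two hydroxyls may compete. Fallback, setting out from olivetol 9 and returning at 13: Vilsmeier–Haack formylation (POCl3, DMF, then aqueous hydrolysis) should give 2,4-dihydroxy-6-pentylbenzaldehyde F3; selective protection of the non-chelated hydroxyl (MOMCl, iPr2NEt, CH2Cl2) gives 2-hydroxy-4-(methoxymethoxy)-6-pentylbenzaldehyde F4; methylation (MeI, K2CO3, DMF) gives 2-methoxy-4-(methoxymethoxy)-6-pentylbenzaldehyde F5; Pinnick oxidation (NaClO2, NaH2PO4, 2-methyl-2-butene) gives 2-methoxy-4-(methoxymethoxy)-6-pentylbenzoic acid F6; benzylation of the carboxylate (BnBr, KHCO3, DMF) rejoins the route at 13.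

3. Step 9. Acyl transfer from the doubly ortho-substituted mixed anhydride to a phenol deactivated by its para ester may be sluggish, with O-trifluoroacetylation of the phenol and ring acylation competing. Fallback, setting out from acid 8 (with phenol 14) and returning at 16: conversion of 8 with (COCl)2 and catalytic DMF in CH2Cl2 into 2,4-dimethoxy-6-pentylbenzoyl chloride F7, then acylation of the sodium phenoxide of 14 (NaH, THF, 0 °C to rt) under basic, non-equilibrating conditions to give 16.

**Further compounds**
F1 | step 3 | 1,3-dimethoxy-5-pentylbenzene | CCCCCc1cc(OC)cc(OC)c1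
F2 | step 3 | 2,4-dimethoxy-6-pentylbenzaldehyde | CCCCCc1cc(OC)cc(OC)c1C=O
F3 | step 4 | 2,4-dihydroxy-6-pentylbenzaldehyde | CCCCCc1cc(O)cc(O)c1C=O
F4 | step 4 | 2-hydroxy-4-(methoxymethoxy)-6-pentylbenzaldehyde | CCCCCc1cc(OCOC)cc(O)c1C=O
F5 | step 4 | 2-methoxy-4-(methoxymethoxy)-6-pentylbenzaldehyde | CCCCCc1cc(OCOC)cc(OC)c1C=O
F6 | step 4 | 2-methoxy-4-(methoxymethoxy)-6-pentylbenzoic acid | CCCCCc1cc(OCOC)cc(OC)c1C(=O)O
F7 | step 9 | 2,4-dimethoxy-6-pentylbenzoyl chloride | CCCCCc1cc(OC)cc(OC)c1C(=O)Cl
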